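**Retrosynthetic overview**
1. The target comes from its tri-O-methyl ether (BBr3 last); the (CH2)12 bridge comes from a macrocyclic aryl enone/styrene by hydrogenation and benzylic deoxygenation.
2. The 20-membered ring is the only ring made (both benzene rings are bought); it is closed by ring-closing metathesis between a ring A styrene and the chain-end alkene.
3. Key C–C bond (C2–C3 of the bridge): directed aldol addition of the lithium enolate of a diaryl ether methyl ketone to dec-9-enal; the aldol OH is eliminated later.
4. The diaryl ether comes from acetosyringone and 3,5-dibromoanisole (Ullmann coupling); the remaining bromide is vinylated by Suzuki coupling.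
5. Order: diaryl ether, vinylation, aldol, macrocycle, dehydration, hydrogenation, deoxygenation, demethylation.

Assumption: the target has no stereocentre and, ring B being symmetrically substituted, no planar chirality, so it is one achiral compound and no stereocontrol is needed.

Naming convention: ring B is the 3,5-dioxygenated 4-aryloxyphenyl ring, ring A the 3-oxygenated 5-aryloxyphenyl ring; bridge carbons run from C1 (on ring B) to C12 (on ring A).

**Step 1**
Reactants: 1 1-(4-hydroxy-3,5-dimethoxyphenyl)ethan-1-one (acetosyringone); 2 1,3-dibromo-5-methoxybenzene (3,5-dibromoanisole, 3 equiv)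
Product: 3 1-[4-(3-bromo-5-methoxyphenoxy)-3,5-dimethoxyphenyl]ethan-1-one
Conditions: CuI (10 mol%), picolinic acid (20 mol%), K3PO4 (2 equiv), DMSO, 100 °C
Reagents that add atoms: none
Why: Ullmann-type C–O coupling in which the monovalent copper picolinate catalyst arylates hindered 2,6-disubstituted phenoxides, and the threefold excess of the symmetric dibromide keeps the reaction at mono-etherification.

**Step 2**
Reactants: 3 1-[4-(3-bromo-5-methoxyphenoxy)-3,5-dimethoxyphenyl]ethan-1-one
Product: 4 1-[4-(3-ethenyl-5-methoxyphenoxy)-3,5-dimethoxyphenyl]ethan-1-one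
Conditions: vinylboronic acid pinacol ester (1.5 equiv), PdCl2(dppf) (3 mol%), K2CO3 (3 equiv), 1,4-dioxane/H2O 4:1, 85 °C
Reagents that add atoms: vinylboronic acid pinacol ester (2-ethenyl-4,4,5,5-tetramethyl-1,3,2-dioxaborolane), C=CB1OC(C)(C)C(C)(C)O1
Why: Suzuki–Miyaura coupling in which zerovalent palladium formed in the flask inserts into the remaining Ar–Br bond and takes the vinyl group from boron, while the methyl ketone is inert to aqueous carbonate.

**Step 3**
Reactants: 5 dec-9-en-1-ol
Product: 6 dec-9-enal
Conditions: TEMPO (10 mol%), PhI(OAc)2 (1.1 equiv), CH2Cl2, rt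
Reagents that add atoms: none
Why: TEMPO-catalysed alcohol oxidation (oxoammonium mechanism) stops cleanly at the aldehyde and leaves the terminal alkene alone.

**Step 4**
Reactants: 4 1-[4-(3-ethenyl-5-methoxyphenoxy)-3,5-dimethoxyphenyl]ethan-1-one; 6 dec-9-enal (1.2 equiv)
Product: 8 rac-1-[4-(3-ethenyl-5-methoxyphenoxy)-3,5-dimethoxyphenyl]-3-hydroxydodec-11-en-1-one, via lithium enolate 7 (not isolated)
Conditions: LiN(iPr)2 (1.1 equiv), THF, −78 °C; then 6, −78 °C; sat. aq NH4Cl
Reagents that add atoms: lithium diisopropylamide, [Li+].CC(C)[N-]C(C)C (its lithium is in 7 only; nothing from it stays in 8)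
Why: Directed (crossed) aldol addition in which the aryl methyl ketone is deprotonated completely before the enolisable aldehyde is added, so only the cross product forms; the new carbinol centre arises as a racemate, which does not matter because step 6 removes it.

**Step 5**
Reactants: 8 rac-1-[4-(3-ethenyl-5-methoxyphenoxy)-3,5-dimethoxyphenyl]-3-hydroxydodec-11-en-1-one
Product: 9 rac-(11E)-3-hydroxy-11-en-1-one macrocycle, tri-O-methyl (bridge: ring B–C(=O)–CH2–CH(OH)–(CH2)7–CH=CH–ring A; E major, Z carried along)
Conditions: second-generation Grubbs catalyst RuCl2(=CHPh)(PCy3)(H2IMes) (5 mol%), 1,4-benzoquinone (10 mol%), CH2Cl2 (1 mM), 40 °C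
Reagents that add atoms: none
Why: Ring-closing olefin metathesis in which the two monosubstituted alkenes are the only olefins present, loss of ethene drives closure of the unstrained 20-membered ring at high dilution, and the E/Z ratio is irrelevant because the alkene is hydrogenated in step 7.

**Step 6**
Reactants: 9 rac-(11E)-3-hydroxy-11-en-1-one macrocycle
Product: 11 (2E,11E)-2,11-dien-1-one macrocycle, tri-O-methyl (bridge: ring B–C(=O)–CH=CH–(CH2)7–CH=CH–ring A), via macrocyclic mesylate 10 (not isolated)
Conditions: MsCl (1.5 equiv), Et3N (1.5 equiv), CH2Cl2, 0 °C; then DBU (3 equiv), rt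
Reagents that add atoms: methanesulfonyl chloride, CS(=O)(=O)Cl (its atoms are in 10 only; nothing from it stays in 11)
Why: Mesylation followed by E1cB elimination of the β-mesyloxy ketone gives the conjugated E-enone and erases the carbinol stereocentre.

**Step 7**
Reactants: 11 (2E,11E)-2,11-dien-1-one macrocycle
Product: 12 saturated 1-oxo macrocycle, tri-O-methyl (bridge: ring B–C(=O)–(CH2)11–ring A)
Conditions: H2 (1 atm), 10% Pd/C, EtOAc, rt
Reagents that add atoms: none
Why: Heterogeneous catalytic hydrogenation saturates both disubstituted C=C bonds at 1 atm, whereas the aryl ketone and the aryl ethers are reduced far more slowly under neutral conditions.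

**Step 8**
Reactants: 12 saturated 1-oxo macrocycle
Product: 13 tri-O-methyl ether of the target (bridge: ring B–(CH2)12–ring A)
Conditions: Et3SiH (5 equiv), CF3CO2H/CH2Cl2 1:1, rt to 50 °C
Reagents that add atoms: none
Why: Ionic hydrogenation (Kursanov–Parnes reduction) in which protonation and hydride transfer give the benzylic alcohol, whose cation, stabilised by the para aryloxy group, takes a second hydride to give the methylene group.

**Step 9**
Reactants: 13 tri-O-methyl ether of the target
Product: 14 target CNP0314249.0 (macrocyclic triphenol)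
Conditions: BBr3 (8 equiv), CH2Cl2, −78 °C to rt; then MeOH, H2O
Reagents that add atoms: none
Why: Lewis-acid ether cleavage in which BBr3 demethylates all three aryl methyl ethers by bromide attack at methyl, while the diaryl ether has no sp3 carbon to attack and survives.

**Compound list**
1 | 1-(4-hydroxy-3,5-dimethoxyphenyl)ethan-1-one (acetosyringone) | CC(=O)c1cc(OC)c(O)c(OC)c1 | starting material
2 | 1,3-dibromo-5-methoxybenzene | COc1cc(Br)cc(Br)c1 | starting material
3 | 1-[4-(3-bromo-5-methoxyphenoxy)-3,5-dimethoxyphenyl]ethan-1-one | CC(=O)c1cc(OC)c(Oc2cc(Br)cc(OC)c2)c(OC)c1 | intermediate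
4 | 1-[4-(3-ethenyl-5-methoxyphenoxy)-3,5-dimethoxyphenyl]ethan-1-one | CC(=O)c1cc(OC)c(Oc2cc(C=C)cc(OC)c2)c(OC)c1 | intermediate
5 | dec-9-en-1-ol | OCCCCCCCCC=C | starting material
6 | dec-9-enal | O=CCCCCCCCC=C | intermediate
7 | lithium 1-[4-(3-ethenyl-5-methoxyphenoxy)-3,5-dimethoxyphenyl]ethen-1-olate (lithium enolate of 4) | [Li+].[O-]C(=C)c1cc(OC)c(Oc2cc(C=C)cc(OC)c2)c(OC)c1 | intermediate (not isolated)
8 | rac-1-[4-(3-ethenyl-5-methoxyphenoxy)-3,5-dimethoxyphenyl]-3-hydroxydodec-11-en-1-one | C=CCCCCCCCC(O)CC(=O)c1cc(OC)c(Oc2cc(C=C)cc(OC)c2)c(OC)c1 | intermediate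
9 | rac-(11E)-3-hydroxy-11-en-1-one macrocycle, tri-O-methyl (racemic carbinol; E shown, Z minor) | O=C1CC(O)CCCCCCC/C=C/c2cc(OC)cc(c2)Oc2c(OC)cc1cc2OC | intermediate
10 | 3-O-methanesulfonate of 9 | O=C1CC(OS(C)(=O)=O)CCCCCCC/C=C/c2cc(OC)cc(c2)Oc2c(OC)cc1cc2OC | intermediate (not isolated)
11 | (2E,11E)-2,11-dien-1-one macrocycle, tri-O-methyl | O=C1/C=C/CCCCCCC/C=C/c2cc(OC)cc(c2)Oc2c(OC)cc1cc2OC | intermediate
12 | saturated 1-oxo macrocycle, tri-O-methyl | O=C1CCCCCCCCCCCc2cc(OC)cc(c2)Oc2c(OC)cc1cc2OC | intermediate
13 | tri-O-methyl ether of the target | COc1cc2cc(c1)Oc1c(OC)cc(cc1OC)CCCCCCCCCCCC2 | intermediate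
14 | CNP0314249.0 (achiral) | Oc1cc2cc(c1)Oc1c(O)cc(cc1O)CCCCCCCCCCCC2 | target

**Step count**
Total: 9 steps. Longest linear sequence: 8 steps (steps 1, 2, 4, 5, 6, 7, 8, 9, from 1 and 2 to 14); step 3 is a one-step side branch.

**Steps most likely to fail, with fallbacks**

Step 1 (Ullmann etherification of a hindered, electron-poor phenoxide). If the copper-catalysed coupling with the aryl bromide stalls, change to an oxidative Chan–Lam–Evans coupling with an arylboron partner, which is well suited to acidic 2,6-disubstituted phenols. The fallback sets out from 2: bromine–lithium exchange (n-BuLi, 1.0 equiv, toluene/THF, −78 °C) gives (3-bromo-5-methoxyphenyl)lithium F1, which is trapped with B(OiPr)3 and hydrolysed with aqueous HCl to (3-bromo-5-methoxyphenyl)boronic acid F2. Coupling of F2 (2 equiv) and 1 with Cu(OAc)2 (1 equiv, divalent copper), pyridine, 4 Å molecular sieves, CH2Cl2, air, rt gives 3, where the route is rejoined.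

Step 5 (macrocyclic metathesis; oligomers or ring-contracted material from alkene migration are the risks). If it fails, close the same ring by an intramolecular Mizoroki–Heck reaction, which needs no vinyl group on ring A, so step 2 is skipped. The fallback sets out from 3: LiN(iPr)2, THF, −78 °C gives lithium 1-[4-(3-bromo-5-methoxyphenoxy)-3,5-dimethoxyphenyl]ethen-1-olate F3, which adds to 6 in the same directed aldol to give rac-1-[4-(3-bromo-5-methoxyphenoxy)-3,5-dimethoxyphenyl]-3-hydroxydodec-11-en-1-one F4. Treating F4 with Pd(OAc)2 (10 mol%), P(o-tol)3 (20 mol%), Et3N, MeCN (2 mM), 85 °C arylates the terminal alkene carbon and gives 9, where the route is rejoined. Any double-bond positional isomers in the bridge converge at 12.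

Step 8 (ionic hydrogenation; it may stop at the benzylic alcohol or trifluoroacetate because the flanked aryloxy group donates only weakly). If it fails, remove the carbonyl by Wolff–Kishner reduction (Huang-Minlon procedure), which does not depend on a benzylic cation. The fallback sets out from 12: N2H4·H2O, KOH, diethylene glycol, 130 °C gives the hydrazone of 12 F5, which on heating to 200 °C loses nitrogen and gives 13, where the route is rejoined. Any methyl ether cleaved by hot KOH is of no consequence because step 9 removes all three.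

**Further compounds**
F1 | step 1 | (3-bromo-5-methoxyphenyl)lithium | [Li]c1cc(Br)cc(OC)c1
F2 | step 1 | (3-bromo-5-methoxyphenyl)boronic acid | COc1cc(Br)cc(B(O)O)c1
F3 | step 5 | lithium 1-[4-(3-bromo-5-methoxyphenoxy)-3,5-dimethoxyphenyl]ethen-1-olate | [Li+].[O-]C(=C)c1cc(OC)c(Oc2cc(Br)cc(OC)c2)c(OC)c1
F4 | step 5 | rac-1-[4-(3-bromo-5-methoxyphenoxy)-3,5-dimethoxyphenyl]-3-hydroxydodec-11-en-1-one | C=CCCCCCCCC(O)CC(=O)c1cc(OC)c(Oc2cc(Br)cc(OC)c2)c(OC)c1
F5 | step 8 | hydrazone of 12 | NN=C1CCCCCCCCCCCc2cc(OC)cc(c2)Oc2c(OC)cc1cc2OC
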